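**Retrosynthetic overview**
1. Target 15 ⇐ tert-butyl ester 14 (acidolysis as the last step).
2. 14 ⇐ aldehyde 8 + pyranone 11: the side chain is attached through a C–O bond (enol ester 13, formed oxidatively from the aldehyde under NHC catalysis), and the acyl group is then relayed to C3 by a 1,3 O→C shift.
3. The only ring, dihydropyranone 11, is formed first by C–O lactonisation of δ-hydroxy-β-keto ester 10, made from ethyl (R)-3-hydroxybutanoate 9 (C6 from the chiral pool).
4. 8 ⇐ diene 6 by selective cleavage of the isopropylidene end; 6 ⇐ Suzuki coupling of (Z)-bromoenoate 3 with (E)-alkenylboronate 5.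
5. 3 ⇐ (S)-2-methylbutan-1-ol 1 (C10′ stereocentre); 5 ⇐ (R)-citronellal 4 (C4′ stereocentre).

Assumption: the 3-acyl-4-hydroxy enol drawn in the SMILES and its tricarbonyl tautomers are treated as one compound, and 1, 4, 9 and the named reagents are taken as commercially available.

**Route**

Step 1
Reactants: 1 (S)-2-methylbutan-1-ol
Product: 3 tert-butyl (2Z,4S)-2-bromo-4-methylhex-2-enoate, via (S)-2-methylbutanal 2 (not isolated)
Conditions: TEMPO (1 mol%), KBr (10 mol%), NaOCl (1.1 equiv), NaHCO3, CH2Cl2/H2O, 0 °C; the dried CH2Cl2 layer is added to Ph3P=CHCO2tBu + NBS (1.2 equiv each, CH2Cl2, −20 °C) and K2CO3, −20 °C → rt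
Reagents that add atoms: tert-butyl (triphenylphosphoranylidene)acetate CC(C)(C)OC(=O)C=P(c1ccccc1)(c1ccccc1)c1ccccc1; N-bromosuccinimide O=C1CCC(=O)N1Br
Why: Anelli (TEMPO/hypochlorite) oxidation gives the α-chiral aldehyde cold and without epimerisation, and Wittig olefination with the stabilised α-bromo ylide made in the flask places the ester trans to the sec-butyl group, i.e. the (Z)-α-bromoenoate, while C4 is carried over unchanged from 1.

Step 2
Reactants: 4 (R)-citronellal [(3R)-3,7-dimethyloct-6-enal]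
Product: 5 2-[(1E,4R)-4,8-dimethylnona-1,7-dien-1-yl]-4,4,5,5-tetramethyl-1,3,2-dioxaborolane
Conditions: CH2(Bpin)2 (1.2 equiv), LiTMP (1.2 equiv), THF, 0 °C; then 4, −78 °C → rt
Reagents that add atoms: bis[(pinacolato)boryl]methane CC1(C)OB(CB2OC(C)(C)C(C)(C)O2)OC1(C)C
Why: Boron-Wittig olefination, in which the α-boryl carbanion adds to the aldehyde and syn B–O elimination gives the (E)-alkenylboronate; the β-stereocentre of 4 is not touched.

Step 3
Reactants: 3 tert-butyl (2Z,4S)-2-bromo-4-methylhex-2-enoate, 5 2-[(1E,4R)-4,8-dimethylnona-1,7-dien-1-yl]-4,4,5,5-tetramethyl-1,3,2-dioxaborolane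
Product: 6 tert-butyl (2E,4S)-2-[(1E,4R)-4,8-dimethylnona-1,7-dien-1-yl]-4-methylhex-2-enoate
Conditions: Pd(dppf)Cl2 (5 mol%), K3PO4 (3 equiv), THF/H2O 5:1, 50 °C
Reagents that add atoms: none
Why: Suzuki–Miyaura coupling proceeds with retention at both alkenyl partners, so the (Z)-bromide and the (E)-boronate give the (E,E)-2-carboxy-1,3-diene with sec-butyl cis to the new vinyl group.

Step 4
Reactants: 6 tert-butyl (2E,4S)-2-[(1E,4R)-4,8-dimethylnona-1,7-dien-1-yl]-4-methylhex-2-enoate
Product: 8 tert-butyl (2E,4S)-4-methyl-2-[(1E,4R)-4-methyl-7-oxohept-1-en-1-yl]hex-2-enoate, via epoxide 7 (not isolated)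
Conditions: mCPBA (1.0 equiv), CH2Cl2, −10 → 0 °C; then H5IO6 (1.3 equiv), THF/H2O, 0 °C → rt, same flask
Reagents that add atoms: m-chloroperoxybenzoic acid OOC(=O)c1cccc(Cl)c1
Why: Prilezhaev epoxidation is selective for the electron-rich trisubstituted alkene over the ester-deactivated cross-conjugated diene, and periodic acid cleaves the epoxide (via the diol, Malaprade) to the aldehyde and acetone without affecting any stereocentre.

Step 5
Reactants: 9 ethyl (3R)-3-hydroxybutanoate
Product: 10 tert-butyl (5R)-5-hydroxy-3-oxohexanoate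
Conditions: LDA (4 equiv), t-BuOAc (4 equiv), THF, −78 °C; then 9, −78 → −30 °C; aq NH4Cl
Reagents that add atoms: tert-butyl acetate CC(=O)OC(C)(C)C
Why: Crossed Claisen condensation with excess lithium enolate of tert-butyl acetate on the unprotected hydroxy ester (the alkoxide and the product enolate protect themselves), leaving the carbinol stereocentre untouched.

Step 6
Reactants: 10 tert-butyl (5R)-5-hydroxy-3-oxohexanoate
Product: 11 (6R)-4-hydroxy-6-methyl-5,6-dihydro-2H-pyran-2-one
Conditions: TFA, CH2Cl2, 0 °C → rt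
Reagents that add atoms: none
Why: Acidolysis of the tert-butyl ester and lactonisation form the ring C–O bond by attack of the C5 hydroxyl on the acyl carbon, so the C–O bond at the stereocentre is never broken and (R) is retained.

Step 7
Reactants: 8 tert-butyl (2E,4S)-4-methyl-2-[(1E,4R)-4-methyl-7-oxohept-1-en-1-yl]hex-2-enoate, 11 (6R)-4-hydroxy-6-methyl-5,6-dihydro-2H-pyran-2-one
Product: 14 tert-butyl (2E,4S)-2-[(1E,4R)-7-[(6R)-4-hydroxy-6-methyl-2-oxo-5,6-dihydro-2H-pyran-3-yl]-4-methyl-7-oxohept-1-en-1-yl]-4-methylhex-2-enoate, via HFIP ester 12 (not isolated), via enol ester 13 (not isolated)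
Conditions: 1,4-dimethyl-1,2,4-triazolium iodide (10 mol%), DBU (20 mol%), 3,3′,5,5′-tetra-tert-butyl-4,4′-diphenoquinone (1.05 equiv), HFIP (2 equiv), THF, rt; then 11 (1.3 equiv), Et3N (2.5 equiv), DMAP (30 mol%), 45 °C; 1 M HCl work-up
Reagents that add atoms: none
Why: Proposed new method: the carbene adds to the aldehyde and the Breslow intermediate is oxidised by the quinone to an acyl azolium, which HFIP intercepts as active ester 12 so that no free aldehyde remains to condense (Knoevenagel) with 11, after which the enol oxygen of 11 is acylated (new C–O bond, enol ester 13) and DMAP or the carbene relays the acyl group by a 1,3 O→C shift to C3, driven by formation of the acidic tricarbonyl enolate, so that an aldehyde instead of a carboxylic acid serves as the acyl donor for a 4-hydroxy-5,6-dihydropyran-2-one (not demonstrated so far to my knowledge) and no stereocentre is touched; the closest known reaction types are the NHC-catalysed oxidative esterification of aldehydes through HFIP active esters and the Steglich-type DCC/DMAP O-acylation–acyl migration of such pyranones.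

Step 8
Reactants: 14 tert-butyl (2E,4S)-2-[(1E,4R)-7-[(6R)-4-hydroxy-6-methyl-2-oxo-5,6-dihydro-2H-pyran-3-yl]-4-methyl-7-oxohept-1-en-1-yl]-4-methylhex-2-enoate
Product: 15 (2E,4S)-2-[(1E,4R)-7-[(6R)-4-hydroxy-6-methyl-2-oxo-5,6-dihydro-2H-pyran-3-yl]-4-methyl-7-oxohept-1-en-1-yl]-4-methylhex-2-enoic acid (target)
Conditions: TFA/CH2Cl2 1:4, 0 °C → rt; evaporate with toluene
Reagents that add atoms: none
Why: Acidolysis of the tert-butyl ester (E1 loss of 2-methylpropene) frees the dienoic acid under conditions to which the acyl-pyranone enol, the lactone, the diene and all three stereocentres are inert.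

**Compound list**
1 | (S)-2-methylbutan-1-ol | CC[C@H](C)CO | starting material
2 | (S)-2-methylbutanal | CC[C@H](C)C=O | intermediate
3 | tert-butyl (2Z,4S)-2-bromo-4-methylhex-2-enoate | CC[C@H](C)/C=C(\Br)C(=O)OC(C)(C)C | intermediate
4 | (R)-citronellal, (3R)-3,7-dimethyloct-6-enal | CC(C)=CCC[C@@H](C)CC=O | starting material
5 | 2-[(1E,4R)-4,8-dimethylnona-1,7-dien-1-yl]-4,4,5,5-tetramethyl-1,3,2-dioxaborolane | CC(C)=CCC[C@@H](C)C/C=C/B1OC(C)(C)C(C)(C)O1 | intermediate
6 | tert-butyl (2E,4S)-2-[(1E,4R)-4,8-dimethylnona-1,7-dien-1-yl]-4-methylhex-2-enoate | CC[C@H](C)/C=C(\C=C\C[C@H](C)CCC=C(C)C)C(=O)OC(C)(C)C | intermediate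
7 | tert-butyl (2E,4S)-2-[(1E,4R)-6-(3,3-dimethyloxiran-2-yl)-4-methylhex-1-en-1-yl]-4-methylhex-2-enoate (both epimers at the oxirane carbon) | CC[C@H](C)/C=C(\C=C\C[C@H](C)CCC1OC1(C)C)C(=O)OC(C)(C)C | intermediate
8 | tert-butyl (2E,4S)-4-methyl-2-[(1E,4R)-4-methyl-7-oxohept-1-en-1-yl]hex-2-enoate | CC[C@H](C)/C=C(\C=C\C[C@H](C)CCC=O)C(=O)OC(C)(C)C | intermediate
9 | ethyl (3R)-3-hydroxybutanoate | C[C@@H](O)CC(=O)OCC | starting material
10 | tert-butyl (5R)-5-hydroxy-3-oxohexanoate | C[C@@H](O)CC(=O)CC(=O)OC(C)(C)C | intermediate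
11 | (6R)-4-hydroxy-6-methyl-5,6-dihydro-2H-pyran-2-one | C[C@@H]1CC(O)=CC(=O)O1 | intermediate
12 | 1,1,1,3,3,3-hexafluoropropan-2-yl (4R,6E,8E,10S)-8-(tert-butoxycarbonyl)-4,10-dimethyldodeca-6,8-dienoate | CC[C@H](C)/C=C(\C=C\C[C@H](C)CCC(=O)OC(C(F)(F)F)C(F)(F)F)C(=O)OC(C)(C)C | intermediate
13 | (6R)-6-methyl-2-oxo-5,6-dihydro-2H-pyran-4-yl (4R,6E,8E,10S)-8-(tert-butoxycarbonyl)-4,10-dimethyldodeca-6,8-dienoate | CC[C@H](C)/C=C(\C=C\C[C@H](C)CCC(=O)OC1=CC(=O)O[C@H](C)C1)C(=O)OC(C)(C)C | intermediate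
14 | tert-butyl (2E,4S)-2-[(1E,4R)-7-[(6R)-4-hydroxy-6-methyl-2-oxo-5,6-dihydro-2H-pyran-3-yl]-4-methyl-7-oxohept-1-en-1-yl]-4-methylhex-2-enoate | CC[C@H](C)/C=C(\C=C\C[C@H](C)CCC(=O)C1=C(O)C[C@@H](C)OC1=O)C(=O)OC(C)(C)C | intermediate
15 | (2E,4S)-2-[(1E,4R)-7-[(6R)-4-hydroxy-6-methyl-2-oxo-5,6-dihydro-2H-pyran-3-yl]-4-methyl-7-oxohept-1-en-1-yl]-4-methylhex-2-enoic acid | CC[C@H](C)/C=C(\C=C\C[C@H](C)CCC(=O)C1=C(O)C[C@@H](C)OC1=O)C(=O)O | target

**Totals**
Total step count: 8.
Longest linear sequence: 5 steps (steps 2, 3, 4, 7, 8 from 4; equally steps 1, 3, 4, 7, 8 from 1).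

**Three steps most likely to fail, with fallbacks**

Step 7 (the proposed oxidative acyl transfer). The HFIP ester may acylate the weakly nucleophilic pyranone enolate too slowly, or the aldehyde may be lost to aldol or acyloin side reactions. The fallback uses known chemistry and sets out from 8. Pinnick oxidation (NaClO2, NaH2PO4, 2-methyl-2-butene, t-BuOH/H2O) gives (4R,6E,8E,10S)-8-(tert-butoxycarbonyl)-4,10-dimethyldodeca-6,8-dienoic acid F1. F1 is joined to 11 with DCC and DMAP in CH2Cl2 (O-acylation, then DMAP-mediated 1,3 acyl migration in the same flask). The fallback comes back to the route at 14.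

Step 4 (selective cleavage in the presence of the diene). The peracid may also attack the C6′=C7′ alkene. The fallback sets out from 5 and epoxidises before the diene exists. mCPBA (1.0 equiv, CH2Cl2, −10 °C) converts 5 into 2-[(1E,4R)-6-(3,3-dimethyloxiran-2-yl)-4-methylhex-1-en-1-yl]-4,4,5,5-tetramethyl-1,3,2-dioxaborolane F2. Suzuki coupling of F2 with 3 under the step 3 conditions gives the epoxide 7, now isolated, where the fallback comes back to the route; H5IO6 then gives 8 as in the second half of step 4.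

Step 1 (in-flask bromo-ylide Wittig on a volatile, epimerisable aldehyde). The yield or the Z/E ratio may be poor. The fallback sets out from 2 and builds the trisubstituted alkene and the diene by allylic-ylide chemistry.
- Hydroalumination of tert-butyl propiolate (DIBAL-H, NMO, THF, 0 °C) and addition of 2 gives the Morita–Baylis–Hillman-type adduct tert-butyl (4S)-3-hydroxy-4-methyl-2-methylidenehexanoate F3 (both C3 epimers).
- Boc2O/DMAP converts F3 into tert-butyl (4S)-3-[(tert-butoxycarbonyl)oxy]-4-methyl-2-methylidenehexanoate F4.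
- PBu3 with (R)-citronellal 4 (SN2′ phosphonium formation, ylide, Wittig olefination) converts F4 directly into the diene; the fallback comes back to the route at 6, and steps 2 and 3 are then not needed.

Further compounds
F1 | step 7 | (4R,6E,8E,10S)-8-(tert-butoxycarbonyl)-4,10-dimethyldodeca-6,8-dienoic acid | CC[C@H](C)/C=C(\C=C\C[C@H](C)CCC(=O)O)C(=O)OC(C)(C)C
F2 | step 4 | 2-[(1E,4R)-6-(3,3-dimethyloxiran-2-yl)-4-methylhex-1-en-1-yl]-4,4,5,5-tetramethyl-1,3,2-dioxaborolane (both epimers at the oxirane carbon) | CC1(C)OC1CC[C@@H](C)C/C=C/B1OC(C)(C)C(C)(C)O1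
F3 | step 1 | tert-butyl (4S)-3-hydroxy-4-methyl-2-methylidenehexanoate (both C3 epimers) | CC[C@H](C)C(O)C(=C)C(=O)OC(C)(C)C
F4 | step 1 | tert-butyl (4S)-3-[(tert-butoxycarbonyl)oxy]-4-methyl-2-methylidenehexanoate (both C3 epimers) | CC[C@H](C)C(OC(=O)OC(C)(C)C)C(=C)C(=O)OC(C)(C)C
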